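## Retrosynthetic overview
1. Target 10 ⇒ 9 ⇒ 8: the two 7-O-benzyl groups come off last, and the di-tert-butylsilylene tether comes off one step earlier.
2. 8 ⇒ 7: cut the central C3'–C3''' biaryl bond. It is made late by a silicon-tethered anodic ortho,ortho dehydrogenative coupling (the new step).
3. 7 ⇒ 6 + 5 and 6 ⇒ 5: the two 4'-O–Si bonds are made one after the other from t-Bu2Si(OTf)2.
4. 5 ⇒ 4 by pKa-controlled 7-O-benzylation, 4 ⇒ 3 by removing C2 (a one-carbon insertion closes the pyranone), and 3 ⇒ 1 + 2 by Friedel–Crafts acylation of resorcinol.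
5. Ring order: rings A and B are bought as arenes and ring C (the pyran-4-one) closes in step 2. A transient seven-membered dioxasilepine ring closes in step 6 and is opened again in step 7.

Assumption: the SMILES carries no stereodescriptor. The molecule has no stereocentre, and its 2,2'-dihydroxybiaryl axis (the other two ortho positions are H) rotates freely at room temperature. There is therefore no enantiomer to select and no stereocontrol is needed.

## Route

Step 1
Reactants: 1 resorcinol; 2 4-hydroxyphenylacetic acid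
Product: 3 1-(2,4-dihydroxyphenyl)-2-(4-hydroxyphenyl)ethan-1-one (2,4,4'-trihydroxydeoxybenzoin)
Conditions: BF3·OEt2 (as solvent), 85 °C, 2 h; then aq. NaOAc
Reagents that add atoms: none
Why: Friedel–Crafts (Nencki-type) C-acylation; BF3 activates the acid, C4 of resorcinol is the most nucleophilic site, and the chelated ortho-hydroxyketone product is deactivated towards a second acylation.

Step 2
Reactants: 3 2,4,4'-trihydroxydeoxybenzoin
Product: 4 daidzein, 7-hydroxy-3-(4-hydroxyphenyl)-4H-chromen-4-one
Conditions: HC(OEt)3 (2 equiv), morpholine (0.3 equiv), DMF, 100 °C, EtOH distilled off; then dil. HCl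
Reagents that add atoms: triethyl orthoformate, CCOC(OCC)OCC
Why: Deoxybenzoin route to isoflavones (one-carbon cyclocondensation); the amine-activated orthoformate condenses with the doubly activated CH2, and the neighbouring 2-OH closes ring C by addition–elimination with loss of ethanol.

Step 3
Reactants: 4 daidzein
Product: 5 7-O-benzyldaidzein, 7-(benzyloxy)-3-(4-hydroxyphenyl)-4H-chromen-4-one
Conditions: BnBr (1.0 equiv), K2CO3 (1.05 equiv), DMF, 25 °C; crystallise
Reagents that add atoms: benzyl bromide, BrCc1ccccc1
Why: Williamson ether synthesis under pKa control; the 7-OH is a vinylogous acid (pKa about 7.5, against about 10 for the 4'-OH), so one equivalent of weak base forms and alkylates mainly the 7-phenolate.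

Step 4
Reactants: 5 7-O-benzyldaidzein
Product: 6 4-(7-benzyloxy-4-oxo-4H-chromen-3-yl)phenoxy(di-tert-butyl)silyl trifluoromethanesulfonate
Conditions: t-Bu2Si(OTf)2 (1.1 equiv), 2,6-lutidine (1.3 equiv), CH2Cl2, −40 → 0 °C, 5 added in portions; evaporate, take up in dry toluene, filter under Ar, evaporate; used crude
Reagents that add atoms: di-tert-butylsilyl bis(trifluoromethanesulfonate), CC(C)(C)[Si](OS(=O)(=O)C(F)(F)F)(OS(=O)(=O)C(F)(F)F)C(C)(C)C
Why: O-silylation (nucleophilic substitution at silicon); the first triflate leaves at or below 0 °C, whereas the second sits on a silicon that now carries two tert-butyl groups and an aryloxy group and is inert without heat and a nucleophilic catalyst, so the reaction stops at 6, and any double substitution only gives 7, the product of the next step.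

Step 5
Reactants: 6 aryloxy(di-tert-butyl)silyl triflate; 5 7-O-benzyldaidzein
Product: 7 bis[4-(7-benzyloxy-4-oxo-4H-chromen-3-yl)phenoxy]di-tert-butylsilane
Conditions: 5 (1.0 equiv), 2,6-lutidine (1.5 equiv), DMAP (0.2 equiv), ClCH2CH2Cl, 60 °C, 12 h; aq. NaHCO3; SiO2
Reagents that add atoms: none
Why: Second O-silylation (silaketal-type tether formation); triflate is a good enough leaving group for the free 4'-phenol of 5 to displace it from the hindered silicon on warming with DMAP, the mild amine bases leave the pyranone intact, and the resulting di-tert-butyl bis(aryloxy)silane is stable to water and chromatography.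

Step 6
Reactants: 7 bis(aryloxy)di-tert-butylsilane
Product: 8 6,6-di-tert-butyl-2,10-bis(7-benzyloxy-4-oxo-4H-chromen-3-yl)dibenzo[d,f][1,3,2]dioxasilepine
Conditions: undivided cell, boron-doped diamond anode, Pt cathode, 3 mA cm−2, 2.2 F mol−1, 7 (10 mM), MeBu3N·O3SOMe (0.1 M), HFIP–CH2Cl2 4:1, 25 °C
Reagents that add atoms: none
Why: Proposed new method: silicon-tethered anodic ortho,ortho dehydrogenative aryl–aryl coupling. In 7 both 4'-oxygens sit on one silicon about 2.6 Å apart, and the two tert-butyl groups squeeze the O–Si–O angle and turn both aryl rings to the same side, so the two carbons ortho to oxygen can meet in a seven-membered transition state; HFIP hydrogen-bonds to the C4 carbonyls, which makes rings A and C and their benzyl ethers harder to oxidise and leaves the silyloxy-substituted ring B as the most electron-rich site; one-electron oxidation at boron-doped diamond gives a ring-B radical cation that HFIP keeps alive long enough to be attacked by the ortho carbon of the tethered neutral ring, and a second oxidation with loss of two protons rearomatises to the dibenzodioxasilepine 8; both oxygens are capped by silicon, so C–O coupling and Pummerer-ketone formation are shut off, the para carbons are substituted and out of reach, and at 10 mM the ring closure outruns intermolecular coupling; the covalent Si–O bonds do not dissociate, so no free phenoxyl radical escapes the tether; at the Pt cathode protons from HFIP are reduced to H2 well before the chromone, so the pyranone is spared, and the fluoride-free electrolyte spares the Si–O bonds; the closest known reaction types are the intermolecular anodic dehydrogenative coupling of phenols and O-silylated phenols in HFIP, the template-directed anodic coupling of simple phenoxyborates and the oxidative cyclisation of carbon-tethered aryl ethers with hypervalent iodine or MoCl5, none of which uses a removable silicon tether or has been shown on a flavonoid.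

Step 7
Reactants: 8 di-tert-butyldibenzodioxasilepine
Product: 9 7,7''-di-O-benzyl-3',3'''-bidaidzein
Conditions: HF·pyridine (10 equiv HF), THF–pyridine, 0 → 25 °C; then aq. NaHCO3
Reagents that add atoms: none
Why: Fluoride-driven desilylation of a di-tert-butylsilylene group; the strong Si–F bond drives cleavage of both aryl Si–O bonds, and the weakly acidic buffered medium leaves the benzyl ethers and the base-sensitive pyranone untouched.

Step 8
Reactants: 9 7,7''-di-O-benzyl-3',3'''-bidaidzein
Product: 10 3',3'''-bidaidzein, 3,3'-(6,6'-dihydroxybiphenyl-3,3'-diyl)bis(7-hydroxy-4H-chromen-4-one) (target)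
Conditions: H2 (1 atm), 10% Pd/C, THF–MeOH, 25 °C, stopped after uptake of 2 equiv H2
Reagents that add atoms: none
Why: Catalytic hydrogenolysis of aryl benzyl ethers; at 1 atm the benzylic C–O bonds cleave much faster than the vinylogous-ester C2=C3 bond of an isoflavone is reduced, and no stereocentre is involved.

## Compound list
1 | resorcinol | Oc1cccc(O)c1 | starting material
2 | 4-hydroxyphenylacetic acid | OC(=O)Cc1ccc(O)cc1 | starting material
3 | 1-(2,4-dihydroxyphenyl)-2-(4-hydroxyphenyl)ethan-1-one | O=C(Cc1ccc(O)cc1)c1ccc(O)cc1O | intermediate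
4 | daidzein | O=c1c(-c2ccc(O)cc2)coc2cc(O)ccc12 | intermediate
5 | 7-O-benzyldaidzein | O=c1c(-c2ccc(O)cc2)coc2cc(OCc3ccccc3)ccc12 | intermediate
6 | 4-(7-benzyloxy-4-oxo-4H-chromen-3-yl)phenoxy(di-tert-butyl)silyl trifluoromethanesulfonate | CC(C)(C)[Si](OS(=O)(=O)C(F)(F)F)(Oc1ccc(cc1)-c1coc2cc(OCc3ccccc3)ccc2c1=O)C(C)(C)C | intermediate
7 | bis[4-(7-benzyloxy-4-oxo-4H-chromen-3-yl)phenoxy]di-tert-butylsilane | CC(C)(C)[Si](Oc1ccc(cc1)-c1coc2cc(OCc3ccccc3)ccc2c1=O)(Oc1ccc(cc1)-c1coc2cc(OCc3ccccc3)ccc2c1=O)C(C)(C)C | intermediate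
8 | 6,6-di-tert-butyl-2,10-bis(7-benzyloxy-4-oxo-4H-chromen-3-yl)dibenzo[d,f][1,3,2]dioxasilepine | CC(C)(C)[Si]1(Oc2ccc(-c3coc4cc(OCc5ccccc5)ccc4c3=O)cc2-c2cc(-c3coc4cc(OCc5ccccc5)ccc4c3=O)ccc2O1)C(C)(C)C | intermediate
9 | 7,7''-di-O-benzyl-3',3'''-bidaidzein, 3,3'-(6,6'-dihydroxybiphenyl-3,3'-diyl)bis[7-(benzyloxy)-4H-chromen-4-one] | O=c1c(-c2ccc(O)c(-c3cc(-c4coc5cc(OCc6ccccc6)ccc5c4=O)ccc3O)c2)coc2cc(OCc3ccccc3)ccc12 | intermediate
10 | 3',3'''-bidaidzein (CNP0386002.0) | O=c1c(-c2ccc(O)c(-c3cc(-c4coc5cc(O)ccc5c4=O)ccc3O)c2)coc2cc(O)ccc12 | target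

## Step count and risks
Total step count: 8, counted from 1 and 2. Longest linear sequence: 8 (compound 5 enters twice, in steps 4 and 5).

Most likely to fail, in order of risk:

**Step 6 (the proposed new step).** The ring-B radical cation may put its charge on the C2=C3 enol ether and be trapped by HFIP at C2. The tethered ring may be too weak a nucleophile, or 8 may be oxidised further than 7. The fallback uses known chemistry. It sets out from 5 and comes back at 10. Iodinate 5 ortho to the free phenol with NIS and catalytic TsOH in MeCN to give 7-(benzyloxy)-3-(4-hydroxy-3-iodophenyl)-4H-chromen-4-one F1. Cap the phenol with BnBr/K2CO3 in DMF to give 7-(benzyloxy)-3-[4-(benzyloxy)-3-iodophenyl]-4H-chromen-4-one F2. Heat F2 with B2pin2 (0.55 equiv), PdCl2(dppf) and K2CO3 in DMSO at 80 °C. Miyaura borylation converts half of it into 7-(benzyloxy)-3-[4-(benzyloxy)-3-(4,4,5,5-tetramethyl-1,3,2-dioxaborolan-2-yl)phenyl]-4H-chromen-4-one F3. This undergoes Suzuki–Miyaura coupling in the same flask with the remaining F2 to give 4',4''',7,7''-tetra-O-benzyl-3',3'''-bidaidzein F4. Hydrogenolysis of all four benzyl ethers (H2, Pd/C, THF–MeOH) gives 10.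

**Step 5 (second Si–O bond at the hindered silicon).** The phenol of 5 may not displace triflate from a silicon that already carries two tert-butyl groups and an aryloxy group, and 6 may hydrolyse to the silanol instead. The fallback gives up the di-tert-butylsilyl centre and builds an unhindered tether from a dichlorosilane. It sets out from 5 and comes back at 9. Treat 5 with i-Pr2SiCl2 (3 equiv) and Et3N in CH2Cl2 at 0 °C, then strip the excess silane in vacuo, to obtain 7-(benzyloxy)-3-{4-[chloro(diisopropyl)silyloxy]phenyl}-4H-chromen-4-one F5. Add one further equivalent of 5 with imidazole in DMF at 25 °C to give bis[4-(7-benzyloxy-4-oxo-4H-chromen-3-yl)phenoxy]diisopropylsilane F6. Electrolyse F6 under the conditions of step 6, with 2,6-lutidine (0.2 equiv) as an acid buffer for the less robust tether. This gives 6,6-diisopropyl-2,10-bis(7-benzyloxy-4-oxo-4H-chromen-3-yl)dibenzo[d,f][1,3,2]dioxasilepine F7. Cleave the tether with HF·pyridine in THF to give 9.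

**Step 3 (selective 7-O-benzylation).** It may give 4'-O-benzyl and bis-benzyl ethers that are hard to separate. The fallback swaps pKa control for a protecting-group relay. It sets out from 4 and comes back at 5. Acetylate 4 with Ac2O/pyridine to give daidzein 4',7-diacetate F8. Cleave only the more electrophilic 7-acetate with PhSH/imidazole in NMP at 0–25 °C to give 4'-O-acetyldaidzein F9. Benzylate the free 7-OH under neutral Mitsunobu conditions (BnOH, PPh3, DIAD, THF) to give 4'-O-acetyl-7-O-benzyldaidzein F10. Remove the acetate by methanolysis (catalytic K2CO3, MeOH–THF) to give 5.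

## Further compounds
F1 | step 6 | 7-(benzyloxy)-3-(4-hydroxy-3-iodophenyl)-4H-chromen-4-one | O=c1c(-c2ccc(O)c(I)c2)coc2cc(OCc3ccccc3)ccc12
F2 | step 6 | 7-(benzyloxy)-3-[4-(benzyloxy)-3-iodophenyl]-4H-chromen-4-one | O=c1c(-c2ccc(OCc3ccccc3)c(I)c2)coc2cc(OCc3ccccc3)ccc12
F3 | step 6 | 7-(benzyloxy)-3-[4-(benzyloxy)-3-(4,4,5,5-tetramethyl-1,3,2-dioxaborolan-2-yl)phenyl]-4H-chromen-4-one | O=c1c(-c2ccc(OCc3ccccc3)c(B3OC(C)(C)C(C)(C)O3)c2)coc2cc(OCc3ccccc3)ccc12
F4 | step 6 | 4',4''',7,7''-tetra-O-benzyl-3',3'''-bidaidzein | O=c1c(-c2ccc(OCc3ccccc3)c(-c3cc(-c4coc5cc(OCc6ccccc6)ccc5c4=O)ccc3OCc3ccccc3)c2)coc2cc(OCc3ccccc3)ccc12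
F5 | step 5 | 7-(benzyloxy)-3-{4-[chloro(diisopropyl)silyloxy]phenyl}-4H-chromen-4-one | CC(C)[Si](Cl)(Oc1ccc(cc1)-c1coc2cc(OCc3ccccc3)ccc2c1=O)C(C)C
F6 | step 5 | bis[4-(7-benzyloxy-4-oxo-4H-chromen-3-yl)phenoxy]diisopropylsilane | CC(C)[Si](Oc1ccc(cc1)-c1coc2cc(OCc3ccccc3)ccc2c1=O)(Oc1ccc(cc1)-c1coc2cc(OCc3ccccc3)ccc2c1=O)C(C)C
F7 | step 5 | 6,6-diisopropyl-2,10-bis(7-benzyloxy-4-oxo-4H-chromen-3-yl)dibenzo[d,f][1,3,2]dioxasilepine | CC(C)[Si]1(Oc2ccc(-c3coc4cc(OCc5ccccc5)ccc4c3=O)cc2-c2cc(-c3coc4cc(OCc5ccccc5)ccc4c3=O)ccc2O1)C(C)C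
F8 | step 3 | daidzein 4',7-diacetate | CC(=O)Oc1ccc(cc1)-c1coc2cc(OC(C)=O)ccc2c1=O
F9 | step 3 | 4'-O-acetyldaidzein | CC(=O)Oc1ccc(cc1)-c1coc2cc(O)ccc2c1=O
F10 | step 3 | 4'-O-acetyl-7-O-benzyldaidzein | CC(=O)Oc1ccc(cc1)-c1coc2cc(OCc3ccccc3)ccc2c1=O
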